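Neighbouring flasks with other charges of substrate can be compared by what the gas inflow can pay for in each.

    gas phase ⇌ dissolved gas, rate k1*(csat - [dissolved gas]) (k1 = 9.44 × 10⁻⁴ s⁻¹, csat = 200 mM)
    substrate + dissolved gas ⇌ target (K2 = 2.0 M⁻¹, k2 = 0.0785 M⁻¹ s⁻¹)
    dissolved gas + target → over-reacted product (k3 = 0.0219 M⁻¹ s⁻¹)
    substrate ⇌ dormant form (K4 = 0.27, k4 = 0.00391 s⁻¹)

substrate 1.4 M; gas phase 200 mM (held); time 3.0 h

- amount of target at 3.0 h, in percent of the substrate charged
- the change that raises the amount of target at 3.0 h, in percent of the substrate charged most ("none" if none brings more than 2 percentage points) (dusk / noon / none)
- amount of target at 3.0 h, in percent of the substrate charged, after noon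

- dusk: doubling the saturation concentration of gas phase, all else as stated
- noon: doubling the transfer coefficient of step 1, all else as stated

The step to the dormant form relaxes in 0.628 min and the step to target in at most 0.294 min, both short against 3.0 h, so my reckoning takes both as settled. Each over-reacted product costs two gas. The burn-out time is therefore the time in which inflow into an empty solution pays two gas for each substrate charged: 4.12 h. This is far longer than either relaxation, so my reckoning holds both steps settled while the charge burns. Setting inflow equal to the gas spent in over-reaction gives, for each size of unburned pool:

| Pool | Free substrate | Gas, of saturation | Gap to saturation | Target |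
|---|---|---|---|---|
| whole charge | 78.7% | 19.8% | 80.2% | 6.24% |
| half the charge | 39.4% | 26.8% | 73.2% | 4.21% |

Reading down the gap column, the gap narrows little, so burning runs nearly steadily while target falls with the pool. By my reckoning, the mean gap times 3.0 h over the burn-out time gives 55.9% of the charge burned, which leaves 44.1% and target near 3.92%. Dusk doubles the saturation concentration of the gas phase and noon doubles the transfer coefficient of step 1; either change cuts the burn-out time to 2.06 h, below the run time, so I expect no gain; my reckoning stops at that direction.

The forecast gives 3.9%, none and 2.2%, on the ground that “Each over-reaction consumes two gas molecules”.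

The simulation gives 3.85%, best change none (dusk −3.3 percentage points, noon −1.7 points) and 2.14% after noon.

At 3.00 h the flask is not at rest: 35% of the charge is still free substrate, over-reacted product stands at 52.2%, and target is made at 0.950 of the rate at which it is used. Ten times the run is 7.28 burn-out times, and there the flask holds 100% over-reacted product, 0% target and dissolved gas at 0.200 M. The target of the asked time is thus a passing amount, already 0.839% at 6.00 h.

For the neighbour with 2.4 M of substrate, the burn-out time scales to 7.06 h, and the first row's gap gives 34.1% burned. The simulation of that neighbour gives 32.7% over-reacted product and 3.79% target.

The numbers are those of an exercise.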